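**Retrosynthetic overview**

- The target comes from its pentasilyl ether by one buffered global desilylation, so nothing else is done once the stereocentre exists.
- Ring C is the only ring that is built and it is closed last, by forming the C2–C3 bond. An α-diazo deoxybenzoin gives a rhodium carbenoid at C3, which inserts enantioselectively into a C–H bond of the ring A ortho-methoxy group; O–CH3 becomes O1–C2H2.
- Enabling feature: C2 is an unsubstituted CH2 bound only to the ring A ether oxygen O1 (a masked aryl methyl ether). C3 lies between the C4 carbonyl and ring B (an aryl/acyl carbene), and C4, C4a and C8a of ring A hold the two carbons in a 1,6 relationship.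
- The diazo ketone comes from the deoxybenzoin by diazo transfer. The deoxybenzoin comes from a ring A acetophenone and a ring B bromide by Pd-catalysed α-arylation (C3–C1' bond).
- The ring B bromide comes from resorcinol by two directed ortho-metalations (allylation with a chain bromide made from geranyl acetate, then bromination) and a MOM-to-silyl exchange. Rings A and B are bought as aromatics.

Key step: step 13

Assumption: the sense of induction of Rh2(PTTL)4 in this insertion cannot be read from a close model; a first run is to establish which enantiomer of the catalyst gives the (3S) product.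

**Route**

Step 1
Reactants: 1 geranyl acetate [(2E)-3,7-dimethylocta-2,6-dien-1-yl acetate]
Product: 2 (2E)-6,7-epoxy-3,7-dimethyloct-2-en-1-yl acetate (racemic epoxide)
Conditions: mCPBA (1.05 equiv), CH2Cl2, 0 °C
Reagents that add atoms: mCPBA, O=C(OO)c1cccc(Cl)c1
Why: Prilezhaev epoxidation should pick the electron-rich 6,7-alkene because the 2,3-alkene is deactivated by the allylic acetate; the racemic epoxide stereocentre is erased in step 2.

Step 2
Reactants: 2 (2E)-6,7-epoxy-3,7-dimethyloct-2-en-1-yl acetate
Product: 3 (2E)-3,7-dimethyloct-2-ene-1,7-diol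
Conditions: LiAlH4, THF, 0 °C → rt; aqueous Rochelle salt
Reagents that add atoms: none
Why: Hydride opening of the trisubstituted epoxide at its less substituted carbon should give the tertiary alcohol while the same reagent cleaves the acetate reductively (epoxide reduction and ester reduction).

Step 3
Reactants: 3 (2E)-3,7-dimethyloct-2-ene-1,7-diol
Product: 4 (6E)-8-bromo-2,6-dimethyloct-6-en-2-ol
Conditions: CBr4, PPh3, CH2Cl2, 0 °C
Reagents that add atoms: carbon tetrabromide, BrC(Br)(Br)Br
Why: The Appel reaction should convert only the primary allylic alcohol by SN2 displacement, leaving the hindered tertiary alcohol and the E-alkene untouched.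

Step 4
Reactants: 4 (6E)-8-bromo-2,6-dimethyloct-6-en-2-ol
Product: 5 {[(6E)-8-bromo-2,6-dimethyloct-6-en-2-yl]oxy}triethylsilane
Conditions: TESOTf, 2,6-lutidine, CH2Cl2, −78 → 0 °C
Reagents that add atoms: triethylsilyl triflate, CC[Si](CC)(CC)OS(=O)(=O)C(F)(F)F
Why: Silylation with a silyl triflate and a hindered pyridine base is the standard way to cap a tertiary alcohol, and the hindered base should not alkylate on the allylic bromide.

Step 5
Reactants: 6 resorcinol
Product: 7 1,3-bis(methoxymethoxy)benzene
Conditions: MOMCl, i-Pr2NEt, CH2Cl2, 0 °C → rt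
Reagents that add atoms: chloromethyl methyl ether, COCCl
Why: Williamson-type O-alkylation of both phenols installs the two MOM groups that later direct both metalations.

Step 6
Reactants: 7 1,3-bis(methoxymethoxy)benzene; 5 {[(6E)-8-bromo-2,6-dimethyloct-6-en-2-yl]oxy}triethylsilane
Product: 10 {[(6E)-8-[2,6-bis(methoxymethoxy)phenyl]-2,6-dimethyloct-6-en-2-yl]oxy}triethylsilane, via aryllithium 8 (not isolated), via arylcopper 9 (not isolated)
Conditions: n-BuLi, THF, 0 °C → rt; CuI, −20 °C; then 5, −78 °C → rt
Reagents that add atoms: none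
Why: Directed ortho-metalation should occur at C2 between the two MOM ethers, and the derived arylcopper should alkylate the primary allylic bromide at its α-carbon (copper-mediated SN2 allylation), which keeps the E-alkene.

Step 7
Reactants: 10 {[(6E)-8-[2,6-bis(methoxymethoxy)phenyl]-2,6-dimethyloct-6-en-2-yl]oxy}triethylsilane
Product: 12 {[(6E)-8-[3-bromo-2,6-bis(methoxymethoxy)phenyl]-2,6-dimethyloct-6-en-2-yl]oxy}triethylsilane, via ring-lithiated arene 11 (not isolated)
Conditions: n-BuLi, TMEDA, Et2O, 0 °C; then BrCCl2CCl2Br, −78 °C → rt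
Reagents that add atoms: 1,2-dibromotetrachloroethane, BrC(Cl)(Cl)C(Cl)(Cl)Br
Why: A second directed ortho-metalation next to a MOM ether, followed by bromine transfer to the aryllithium, places the bromide without any electrophilic bromine that could attack the chain alkene.

Step 8
Reactants: 12 {[(6E)-8-[3-bromo-2,6-bis(methoxymethoxy)phenyl]-2,6-dimethyloct-6-en-2-yl]oxy}triethylsilane
Product: 13 4-bromo-2-[(2E)-7-hydroxy-3,7-dimethyloct-2-en-1-yl]benzene-1,3-diol
Conditions: HCl (1 M in MeOH), MeOH, rt
Reagents that add atoms: none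
Why: Acid-catalysed acetal exchange with methanol removes both MOM groups (the TES ether is solvolysed as well) under conditions too mild to protonate the trisubstituted alkene or ionise the tertiary alcohol.

Step 9
Reactants: 13 4-bromo-2-[(2E)-7-hydroxy-3,7-dimethyloct-2-en-1-yl]benzene-1,3-diol
Product: 15 4-bromo-1,3-bis(tert-butyldimethylsilyloxy)-2-[(2E)-3,7-dimethyl-7-(trimethylsilyloxy)oct-2-en-1-yl]benzene, via bis(TBS) ether 14 (not isolated)
Conditions: TBSCl, imidazole, DMF, rt; then TMSCl, 0 °C → rt
Reagents that add atoms: tert-butyldimethylsilyl chloride, CC(C)(C)[Si](C)(C)Cl; trimethylsilyl chloride, C[Si](C)(C)Cl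
Why: Imidazole-promoted silylation with TBSCl should take only the two phenols, after which the smaller TMSCl caps the tertiary alcohol, so that no oxygen of ring B carries a C–H bond that a carbenoid could attack.

Step 10
Reactants: 16 1-(2,4-dihydroxy-6-methoxyphenyl)ethanone
Product: 17 1-[2-methoxy-4,6-bis(triisopropylsilyloxy)phenyl]ethanone
Conditions: TIPSCl, imidazole, DMAP (cat.), DMF, 50 °C
Reagents that add atoms: triisopropylsilyl chloride, CC(C)[Si](Cl)(C(C)C)C(C)C
Why: Imidazole-promoted silylation should cap both phenols, the chelated one included, and the bulky triisopropylsilyl group is chosen because it resists oxygen-to-oxygen migration in the later enolates.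

Step 11
Reactants: 17 1-[2-methoxy-4,6-bis(triisopropylsilyloxy)phenyl]ethanone; 15 4-bromo-1,3-bis(tert-butyldimethylsilyloxy)-2-[(2E)-3,7-dimethyl-7-(trimethylsilyloxy)oct-2-en-1-yl]benzene
Product: 18 2-{2,4-bis(tert-butyldimethylsilyloxy)-3-[(2E)-3,7-dimethyl-7-(trimethylsilyloxy)oct-2-en-1-yl]phenyl}-1-[2-methoxy-4,6-bis(triisopropylsilyloxy)phenyl]ethanone
Conditions: Pd2(dba)3 (2.5 mol %), XPhos (6 mol %), K3PO4, toluene, 90 °C
Reagents that add atoms: none
Why: Palladium-catalysed α-arylation of an aryl methyl ketone (Buchwald–Hartwig type) with a weak phosphate base should join the two halves at C3–C1' and stop at monoarylation because the product enolate is hindered, while the silyl ethers tolerate the base.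

Step 12
Reactants: 18 the deoxybenzoin of step 11
Product: 19 2-diazo-2-{2,4-bis(tert-butyldimethylsilyloxy)-3-[(2E)-3,7-dimethyl-7-(trimethylsilyloxy)oct-2-en-1-yl]phenyl}-1-[2-methoxy-4,6-bis(triisopropylsilyloxy)phenyl]ethanone
Conditions: p-ABSA, DBU, MeCN, 0 °C → rt
Reagents that add atoms: 4-acetamidobenzenesulfonyl azide, CC(=O)Nc1ccc(cc1)S(=O)(=O)N=[N+]=[N-]
Why: Regitz diazo transfer to the benzylic methylene of an aryl benzyl ketone, which is acidic enough for DBU, is the standard entry to α-aryl-α-diazo ketones.

Step 13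
Reactants: 19 the α-diazo deoxybenzoin of step 12
Product: 20 (3S)-3-{2,4-bis(tert-butyldimethylsilyloxy)-3-[(2E)-3,7-dimethyl-7-(trimethylsilyloxy)oct-2-en-1-yl]phenyl}-5,7-bis(triisopropylsilyloxy)-2,3-dihydro-4H-chromen-4-one
Conditions: Rh2(PTTL)4 (dirhodium tetrakis[N-phthaloyl-tert-leucinate], 1 mol %, enantiomer chosen for the 3S configuration of 20), 4 Å MS, toluene, −30 → 0 °C, slow addition of 19
Reagents that add atoms: none
Why: Loss of N2 from 19 at the dirhodium tetracarboxylate gives an electrophilic aryl/acyl rhodium carbenoid at the future C3, which inserts into a C–H bond of the ring A ortho-methoxy group through a concerted, asynchronous three-centre transition state (hydride shift running ahead of C–C bond formation), so that O–CH3 becomes O1–C2H2 and the C2–C3 bond is made. The closest known reaction type is the enantioselective dirhodium-carboxylate-catalysed intramolecular C–H insertion of ortho-alkoxyaryl α-diazo ketones to chroman-4-ones and of ortho-alkoxyaryl diazoacetates to 2,3-dihydrobenzofurans, together with the insertion of aryl/acceptor carbenoids into methyl ether C–H bonds. Ring C is closed in the 1,6-insertion mode through a six-membered cyclic transition state in which the carbenoid carbon, C4, C4a, C8a, O1 and the methyl carbon become the pyranone ring. The single new stereocentre C3 is the former carbenoid carbon; there is no substrate control, and its configuration is fixed by the face of the carbenoid that the C–H bond reaches inside the chiral pocket of the four N-phthaloyl-tert-leucinate ligands. The step needs site selectivity for the methoxy C–H bonds, and the substrate secures it because these are the only oxygen-activated C(sp3)–H bonds within reach: every other oxygen carries silicon and has no α-C–H (so neither a 1,5-insertion at the 2'-oxygen of ring B nor a second 1,6-insertion at the 5-oxygen of ring A can occur), the tertiary alcohol is masked, the chain alkene is meta to the carbenoid-bearing carbon and cannot reach it, and oxonium ylide formation at the methyl ether is reversible and has no productive exit. Slow addition at low temperature should keep carbene dimerisation and intermolecular attack on the chain alkene below the intramolecular insertion.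

Step 14
Reactants: 20 the pentasilyl isoflavanone of step 13
Product: 21 (3S)-3-{2,4-dihydroxy-3-[(2E)-7-hydroxy-3,7-dimethyloct-2-en-1-yl]phenyl}-5,7-dihydroxy-2,3-dihydro-4H-chromen-4-one (target)
Conditions: TBAF/AcOH (1:1.1, 7 equiv), THF, 0 °C → rt; pH 6 phosphate work-up
Reagents that add atoms: none
Why: Fluoride-mediated desilylation buffered with acetic acid should cleave the four aryl silyl ethers and the tertiary trimethylsilyl ether while keeping the medium too weakly basic to enolise C3 or to open ring C, so the configuration set in step 13 is kept.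

**Compound list**

1 | geranyl acetate | C/C(=C\COC(C)=O)CCC=C(C)C | starting material
2 | (2E)-6,7-epoxy-3,7-dimethyloct-2-en-1-yl acetate (racemic) | C/C(=C\COC(C)=O)CCC1OC1(C)C | intermediate
3 | (2E)-3,7-dimethyloct-2-ene-1,7-diol | C/C(=C\CO)CCCC(C)(C)O | intermediate
4 | (6E)-8-bromo-2,6-dimethyloct-6-en-2-ol | C/C(=C\CBr)CCCC(C)(C)O | intermediate
5 | {[(6E)-8-bromo-2,6-dimethyloct-6-en-2-yl]oxy}triethylsilane | C/C(=C\CBr)CCCC(C)(C)O[Si](CC)(CC)CC | intermediate
6 | resorcinol | Oc1cccc(O)c1 | starting material
7 | 1,3-bis(methoxymethoxy)benzene | COCOc1cccc(OCOC)c1 | intermediate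
8 | 2-lithio-1,3-bis(methoxymethoxy)benzene (not isolated) | [Li]c1c(OCOC)cccc1OCOC | intermediate
9 | [2,6-bis(methoxymethoxy)phenyl]copper (not isolated) | [Cu]c1c(OCOC)cccc1OCOC | intermediate
10 | {[(6E)-8-[2,6-bis(methoxymethoxy)phenyl]-2,6-dimethyloct-6-en-2-yl]oxy}triethylsilane | C/C(=C\Cc1c(OCOC)cccc1OCOC)CCCC(C)(C)O[Si](CC)(CC)CC | intermediate
11 | 3-lithio derivative of 10, lithium ortho to a MOM ether (not isolated) | C/C(=C\Cc1c(OCOC)ccc([Li])c1OCOC)CCCC(C)(C)O[Si](CC)(CC)CC | intermediate
12 | {[(6E)-8-[3-bromo-2,6-bis(methoxymethoxy)phenyl]-2,6-dimethyloct-6-en-2-yl]oxy}triethylsilane | C/C(=C\Cc1c(OCOC)ccc(Br)c1OCOC)CCCC(C)(C)O[Si](CC)(CC)CC | intermediate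
13 | 4-bromo-2-[(2E)-7-hydroxy-3,7-dimethyloct-2-en-1-yl]benzene-1,3-diol | C/C(=C\Cc1c(O)ccc(Br)c1O)CCCC(C)(C)O | intermediate
14 | (6E)-8-[3-bromo-2,6-bis(tert-butyldimethylsilyloxy)phenyl]-2,6-dimethyloct-6-en-2-ol (not isolated) | C/C(=C\Cc1c(O[Si](C)(C)C(C)(C)C)ccc(Br)c1O[Si](C)(C)C(C)(C)C)CCCC(C)(C)O | intermediate
15 | 4-bromo-1,3-bis(tert-butyldimethylsilyloxy)-2-[(2E)-3,7-dimethyl-7-(trimethylsilyloxy)oct-2-en-1-yl]benzene | C/C(=C\Cc1c(O[Si](C)(C)C(C)(C)C)ccc(Br)c1O[Si](C)(C)C(C)(C)C)CCCC(C)(C)O[Si](C)(C)C | intermediate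
16 | 1-(2,4-dihydroxy-6-methoxyphenyl)ethanone | CC(=O)c1c(O)cc(O)cc1OC | starting material
17 | 1-[2-methoxy-4,6-bis(triisopropylsilyloxy)phenyl]ethanone | CC(=O)c1c(O[Si](C(C)C)(C(C)C)C(C)C)cc(O[Si](C(C)C)(C(C)C)C(C)C)cc1OC | intermediate
18 | 2-{2,4-bis(tert-butyldimethylsilyloxy)-3-[(2E)-3,7-dimethyl-7-(trimethylsilyloxy)oct-2-en-1-yl]phenyl}-1-[2-methoxy-4,6-bis(triisopropylsilyloxy)phenyl]ethanone | C/C(=C\Cc1c(O[Si](C)(C)C(C)(C)C)ccc(CC(=O)c2c(OC)cc(O[Si](C(C)C)(C(C)C)C(C)C)cc2O[Si](C(C)C)(C(C)C)C(C)C)c1O[Si](C)(C)C(C)(C)C)CCCC(C)(C)O[Si](C)(C)C | intermediate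
19 | 2-diazo derivative of 18 (diazo group on the carbon between the carbonyl and ring B) | C/C(=C\Cc1c(O[Si](C)(C)C(C)(C)C)ccc(C(=[N+]=[N-])C(=O)c2c(OC)cc(O[Si](C(C)C)(C(C)C)C(C)C)cc2O[Si](C(C)C)(C(C)C)C(C)C)c1O[Si](C)(C)C(C)(C)C)CCCC(C)(C)O[Si](C)(C)C | intermediate
20 | (3S)-3-{2,4-bis(tert-butyldimethylsilyloxy)-3-[(2E)-3,7-dimethyl-7-(trimethylsilyloxy)oct-2-en-1-yl]phenyl}-5,7-bis(triisopropylsilyloxy)-2,3-dihydro-4H-chromen-4-one | C/C(=C\Cc1c(O[Si](C)(C)C(C)(C)C)ccc([C@H]2COc3cc(O[Si](C(C)C)(C(C)C)C(C)C)cc(O[Si](C(C)C)(C(C)C)C(C)C)c3C2=O)c1O[Si](C)(C)C(C)(C)C)CCCC(C)(C)O[Si](C)(C)C | intermediate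
21 | (3S)-3-{2,4-dihydroxy-3-[(2E)-7-hydroxy-3,7-dimethyloct-2-en-1-yl]phenyl}-5,7-dihydroxy-2,3-dihydro-4H-chromen-4-one | C/C(=C\Cc1c(O)ccc([C@H]2COc3cc(O)cc(O)c3C2=O)c1O)CCCC(C)(C)O | target

**Step count**

Total: 14 steps. Longest linear sequence: 12 steps (steps 1–4, 6–9, 11–14).

**Steps most likely to fail, with fallbacks**

1. Step 13. The enantiofacial discrimination at the carbenoid may be low, because the ortho-silyloxy group twists ring B out of conjugation and makes the carbenoid more reactive. The C3 configuration may also erode by enolisation of the product. Fallback: setting out from 19, the ring is closed with the achiral catalyst Rh2(esp)2 in CH2Cl2 to the racemic pentasilyl isoflavanone F1. Soft enolisation (TMSOTf, Et3N, CH2Cl2, 0 °C) should then give the 4-trimethylsilyloxy-2H-chromene F2. Catalytic enantioselective protonation of this silyl enol ether (BINOL-derived chiral N-triflyl thiophosphoramide, phenol as stoichiometric proton source, toluene, low temperature) is a known way to set the α-aryl stereocentre of cyclic 2-aryl ketones and comes back to the route at 20.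

2. Step 11. The ketone enolate may transfer silicon from the ortho oxygen to the enolate oxygen at 90 °C, the coupling may stall at the bromide flanked by a silyloxy group, or a second arylation may follow. Fallback: setting out from 17, soft enolisation (TMSOTf, Et3N, CH2Cl2, 0 °C) gives the trimethylsilyl enol ether F3 without a free alkali enolate. Palladium-catalysed arylation of F3 with bromide 15 through the tin enolate made in the flask (Bu3SnF, PdCl2[P(o-tol)3]2, toluene, reflux) comes back to the route at 18.

3. Step 7. Deprotonation may occur at the doubly activated benzylic/allylic CH2 (lateral lithiation) instead of at the ring, which would move the alkene and place bromine in the chain. Fallback: setting out from 7, both halogens are placed before the chain. Directed ortho-metalation and iodine quench (n-BuLi, THF; I2) give 2-iodo-1,3-bis(methoxymethoxy)benzene F4. Electrophilic bromination para to a MOM ether (NBS, MeCN, 0 °C) gives 1-bromo-3-iodo-2,4-bis(methoxymethoxy)benzene F5. Selective iodine–lithium exchange (n-BuLi, THF, −78 °C), transmetalation with CuI and allylation with bromide 5 come back to the route at 12, bypassing 10 and 11.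

**Further compounds**

F1 | step 13 | racemic 3-{2,4-bis(tert-butyldimethylsilyloxy)-3-[(2E)-3,7-dimethyl-7-(trimethylsilyloxy)oct-2-en-1-yl]phenyl}-5,7-bis(triisopropylsilyloxy)-2,3-dihydro-4H-chromen-4-one | C/C(=C\Cc1c(O[Si](C)(C)C(C)(C)C)ccc(C2COc3cc(O[Si](C(C)C)(C(C)C)C(C)C)cc(O[Si](C(C)C)(C(C)C)C(C)C)c3C2=O)c1O[Si](C)(C)C(C)(C)C)CCCC(C)(C)O[Si](C)(C)C
F2 | step 13 | 4-trimethylsilyloxy-2H-chromene (silyl enol ether) of F1 | C/C(=C\Cc1c(O[Si](C)(C)C(C)(C)C)ccc(C2=C(O[Si](C)(C)C)c3c(O[Si](C(C)C)(C(C)C)C(C)C)cc(O[Si](C(C)C)(C(C)C)C(C)C)cc3OC2)c1O[Si](C)(C)C(C)(C)C)CCCC(C)(C)O[Si](C)(C)C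
F3 | step 11 | {1-[2-methoxy-4,6-bis(triisopropylsilyloxy)phenyl]ethenyl}oxy(trimethyl)silane | C=C(O[Si](C)(C)C)c1c(O[Si](C(C)C)(C(C)C)C(C)C)cc(O[Si](C(C)C)(C(C)C)C(C)C)cc1OC
F4 | step 7 | 2-iodo-1,3-bis(methoxymethoxy)benzene | COCOc1cccc(OCOC)c1I
F5 | step 7 | 1-bromo-3-iodo-2,4-bis(methoxymethoxy)benzene | COCOc1ccc(Br)c(OCOC)c1I
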